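Assumption: the (S)-biphenolate molybdenum complex is taken to deliver the (R) centre in step 8; if the sense of induction is the reverse, the mirror-image complex is used and nothing else changes.
Remark on names: systematic names number the heptene from the styrene end, so C5 of the discussion is C3 of the names.

## The problem

The target (24) is an open-chain diarylheptanoid grafted onto a chalcone. No ring has to be made, but a fully substituted phloroglucinol ring carries a methoxy group, two free phenols, a cinnamoyl group and a 1,7-diarylhept-1-en-3-yl chain. Ring A is numbered here from the methoxy carbon A1 through A2 (H), A3 (OH), A4 (side chain) and A5 (OH) to the acyl carbon A6. The heptene is numbered from its saturated end, C1 (benzylic CH2) to C7 (styrene CH), so the stereocentre is C5 on A4 and the alkene is C6=C7. C5 is the only stereocentre, so it must be set by a catalyst; once set it is benzylic and allylic, and strong base or alkene migration can erase it. C5 also lies between the two ortho oxygens of ring A, which makes any bond formation at C5 itself sterically costly. The finished molecule is fragile: the 2'-hydroxychalcone closes to a flavanone under acid or heat, the 4-hydroxystyrene is acid-sensitive and can be trapped by the A3 phenol, and two conjugated alkenes forbid any late hydrogenation. Two features help. Ring A is symmetric about the A1–A4 axis until it is acylated, so A2 and A6 are equivalent. C5 carries two carbon arms, C4 and C6, which become enantiotopic if both are the alkene carbons of a cyclopropene whose saturated carbon is C5; opening that ring by metathesis makes no bond at C5, yet fixes C5 and differentiates the arms.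

## Retrosynthesis

24 ⇒ 23. The last cut is at the five phenolic O–H bonds, giving the pentakis(methoxymethyl) ether 23. Acetal ethers are preferred to silyl ethers, which migrate from oxygen to carbon in an ortho-lithiated ring A, and to benzyl ethers, which cannot be removed beside two alkenes. One group on every phenol means one deprotection. The forward step must cleave five acetals with dilute acid without closing the chalcone to the flavanone.

23 ⇒ 22 ⇒ 18 + 20. Cutting the A6–C(=O) bond removes the whole enone. Ring A becomes the nucleophile (aryllithium 21 from iodide 18) and the three-carbon unit the electrophile (aldehyde 20); the benzylic, allylic alcohol 22 is then oxidised. The neighbouring cut through the enone Cα–Cβ bond (aldol condensation of an acetophenone) costs the same number of steps and is kept in reserve. Iodide 18 comes from 17 by iodination; only mono- against di-substitution needs control, because A2 and A6 are equivalent. Direct deprotonation of 17 at A6 is avoided, since it needs butyllithium at 0 °C, where the more acidic C5–H is at risk; iodine–lithium exchange is over in minutes at −78 °C.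

17 ⇒ 12 + 15. The saturated chain is cut at C2–C3. The vinyl group of 12 is hydroborated at C3 and the alkylborane 16 is coupled with the primary bromide 15. A cut that leaves an alkene in the chain is excluded, because it could not be reduced beside C6=C7. The precursor 12 has a terminal and an internal alkene, so a hindered borane can tell them apart. Bromide 15 is two steps from 13.

12 ⇒ 11 + 10. This is the key cut: the C6=C7 and C3=C4 double bonds are opened together, and C4 and C6 are joined in the 3-arylcyclopropene 11, with 10 as the cross partner. The precursor is achiral and has no alkene geometry. Against cuts that make a bond at C5 (allylic substitution, conjugate addition), this one reacts only at the unhindered C4 and C6. The forward reaction must choose between two enantiotopic alkene carbons, give the E alkene, and capture the opened alkylidene with 10 and not with more 11. Compound 11 must be made and used fresh and dilute, since 3-monosubstituted cyclopropenes dimerise by the ene reaction.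

11 ⇒ 7 ⇒ 6 ⇒ 5 ⇒ 4. The strained double bond is made last, by fluoride-induced loss of silicon and bromine from the vicinal bromosilane 7. Two neighbouring routes were weighed and set aside:
- Transfer of the ring A arylcarbene to a silylacetylene is shorter, but a carbene next to an ortho O–CH2–O group inserts into that C–H bond to give a dihydrobenzofuran.
- Base-induced loss of HBr from the simple 2-arylcyclopropyl bromide can remove the benzylic hydrogen and form the wrong, conjugated cyclopropene.

In 7 only the C–Si and C–Br bonds are activated, so the alkene can only form between C4 and C6, and 7 is a stable storage form. Bromosilane 7 comes from the alkenylsilane 5 by dibromocarbene addition (6) and monoreduction, and 5 from aldehyde 4 by silyl-olefination.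

4 ⇒ 2 ⇒ 1, and the partners. Aldehyde 4 is cut at the A4–CHO bond to the bis-acetal 2 of commercial 1; lithiation between the two acetal oxygens (3) places the carbon that becomes C5. Styrene 10 comes from commercial 8 through phenolate 9, and aldehyde 20 from commercial 19, each in one step.

## Roads not taken

Alternative 1: The cut is at both aryl–alkene bonds (C7–aryl and enone Cβ–aryl) at the very end. The bis-alkene A2, carrying a vinyl group on C5 and an acryloyl group on A6, would be arylated twice by boronic acid A3 under oxidative catalysis with divalent palladium to give the pentasilyl ether A1.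
- Merits: the two termini are identical, so one reagent makes two bonds. The silyl ethers come off with fluoride, which is gentler than acid on five acetals; in this respect the road is better than the chosen one.
- Weak points: A2 holds an aryl vinyl ketone that polymerises easily. After arylpalladation of the C5 vinyl group, β-hydride elimination can take the C5–H and move the alkene to C5=C6, which erases the stereocentre. Above all, A2 already contains C5, so the stereocentre is postponed and must still be made at the hindered carbon.
- Comparison: the chosen plan gives up the fluoride end game, but it makes the styrene and the stereocentre in one event and never places an alkylpalladium next to C5.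

Alternative 2: The cut is at A4–C5 and A3–O, with ring A as an aryne. The aryne from silyl triflate A5 would add the carbonyl of aldehyde 20; the ortho-quinone methide formed would close by oxa-6π electrocyclisation to the 2H-chromene A4.
- Merits: one step joins ring A to C5, installs C6=C7 with its aryl group and places the A3 oxygen. It needs no intermediate as fragile as 11 and reaches the C5–C7 array in fewer steps than the chosen plan reaches 12.
- Weak points: A4 is racemic, its only stereocentre is C7, and it equilibrates by ring opening. C5 must then be created by opening the pyran with the four-carbon chain under enantiocontrol, a reaction that is not established and that again forms a bond at the hindered carbon. The aryne regiochemistry rests on the bias of a single acetal oxygen, and A5 needs its own synthesis.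
- Comparison: shorter on paper. The chosen plan sets against it that its key step delivers C5 as one enantiomer with both arms in place, whereas here the enantioselective step is still to be invented after the key step.

Alternative 3: The cut is at C3–C4 and C5–C6 across the ring A styrene A7. The primary radical from iodide A8 would add to the terminal carbon of A7, and the benzylic radical at C5 would be captured by a chiral alkenylnickel species from bromostyrene A9 to give A6.
- Merits: three simple pieces give the whole heptene and the stereocentre in one step. In step economy this road is clearly better than the chosen one, and it avoids a strained intermediate.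
- Weak points: an unstabilised primary radical adds slowly to a styrene twisted out of conjugation by two ortho silyloxy groups, and direct alkyl–alkenyl coupling competes. The enantio-determining capture happens at C5, the most hindered site. The silyl ethers of A6 then conflict with lithiation of ring A for the acylation.
- Comparison: the chosen plan is longer. It sets against this that its stereo-determining event happens at C4 and C6, away from the ortho oxygens, and that its protecting groups serve the end game.

Key step: step 8

## Route

Step 1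
Reactants: 1 5-methoxyresorcinol
Product: 2 1-methoxy-3,5-bis(methoxymethoxy)benzene
Conditions: NaH, MOMCl, DMF, 0 °C to 22 °C
Reagents that add atoms: chloromethyl methyl ether, COCCl
Why: Double Williamson etherification of the sodium phenoxides; the acetal ethers direct the lithiation of step 2 and stay inert to every base, organometallic and metal catalyst used later.

Step 2
Reactants: 2 1-methoxy-3,5-bis(methoxymethoxy)benzene
Product: 4 4-methoxy-2,6-bis(methoxymethoxy)benzaldehyde, via aryllithium 3 (not isolated)
Conditions: n-BuLi, TMEDA, THF, 0 °C; then DMF, 0 °C to 22 °C; then H2O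
Reagents that add atoms: N,N-dimethylformamide, CN(C)C=O
Why: Directed ortho-metalation: the carbon between the two acetal ethers is flanked by two chelating oxygens and should be lithiated in preference to the carbons next to the methoxy group, and DMF formylates 3; an unsymmetrical isomer, if formed, is removed at this stage.

Step 3
Reactants: 4 4-methoxy-2,6-bis(methoxymethoxy)benzaldehyde
Product: 5 (E)-{2-[4-methoxy-2,6-bis(methoxymethoxy)phenyl]ethenyl}trimethylsilane
Conditions: Me3SiCHBr2, CrCl2, THF, 22 °C
Reagents that add atoms: (dibromomethyl)trimethylsilane, C[Si](C)(C)C(Br)Br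
Why: Takai-type silyl-olefination: the geminal dichromium reagent adds to the aldehyde and eliminates to the (E)-alkenylsilane under neutral conditions that tolerate the hindered, electron-rich aldehyde and the acetals.

Step 4
Reactants: 5 (E)-{2-[4-methoxy-2,6-bis(methoxymethoxy)phenyl]ethenyl}trimethylsilane
Product: 6 trans-{2,2-dibromo-3-[4-methoxy-2,6-bis(methoxymethoxy)phenyl]cyclopropyl}trimethylsilane (racemic)
Conditions: CHBr3, 50% aq NaOH, BnEt3NCl (cat.), CH2Cl2, 22 to 40 °C
Reagents that add atoms: bromoform, BrC(Br)Br
Why: Phase-transfer dibromocyclopropanation: the electrophilic carbene adds stereospecifically to the alkenylsilane, the only π bond in 5 that it attacks, so aryl and silyl stay trans.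

Step 5
Reactants: 6 trans-{2,2-dibromo-3-[4-methoxy-2,6-bis(methoxymethoxy)phenyl]cyclopropyl}trimethylsilane
Product: 7 {2-bromo-3-[4-methoxy-2,6-bis(methoxymethoxy)phenyl]cyclopropyl}trimethylsilane (aryl and silyl trans; both epimers at the bromine-bearing carbon; racemic)
Conditions: EtMgBr, Ti(OiPr)4 (5 mol%), Et2O, 22 °C; then H2O
Reagents that add atoms: none
Why: Titanium-catalysed hydrodebromination of a geminal dibromocyclopropane by EtMgBr stops at the monobromide; both epimers are usable because either has bromine on the carbon next to the silicon-bearing one.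

Step 6
Reactants: 8 4-acetoxystyrene
Product: 10 1-ethenyl-4-(methoxymethoxy)benzene, via potassium phenolate 9 (not isolated)
Conditions: KOtBu, THF, 0 °C; then MOMCl, 0 °C to 22 °C
Reagents that add atoms: chloromethyl methyl ether, COCCl
Why: Acyl transfer from the aryl acetate to tert-butoxide gives phenolate 9, which is alkylated in the same flask (Williamson etherification), so polymerisable 4-vinylphenol is never isolated.

Step 7
Reactants: 7 {2-bromo-3-[4-methoxy-2,6-bis(methoxymethoxy)phenyl]cyclopropyl}trimethylsilane
Product: 11 2-(cycloprop-2-en-1-yl)-5-methoxy-1,3-bis(methoxymethoxy)benzene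
Conditions: Bu4NF, THF, 0 to 22 °C; pentane/H2O; filtration through basic Al2O3; 4 Å sieves; cold solution used the same day
Reagents that add atoms: none
Why: Fluoride-induced 1,2-elimination of a 2-halo-1-silylcyclopropane, a known route to cyclopropenes: attack at silicon expels bromide from the neighbouring carbon, so the alkene can only form between C4 and C6 and the benzylic C5–H is untouched; 11 is kept dilute and cold because such cyclopropenes dimerise by the ene reaction.

Step 8
Reactants: 11 2-(cycloprop-2-en-1-yl)-5-methoxy-1,3-bis(methoxymethoxy)benzene; 10 1-ethenyl-4-(methoxymethoxy)benzene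
Product: 12 5-methoxy-1,3-bis(methoxymethoxy)-2-{(1E,3R)-1-[4-(methoxymethoxy)phenyl]penta-1,4-dien-3-yl}benzene
Conditions: Mo(N-2,6-iPr2C6H3)(CHCMe2Ph)[(S)-3,3'-tBu2-5,5',6,6'-Me4-biphenyl-2,2'-diolate] (5 mol%), 10 (3 equiv), C6H6, 22 °C, slow addition of 11, inert atmosphere
Reagents that add atoms: none
Why: Proposed new method: the precatalyst is converted by 10 into the arylmethylidene Mo=CH(C6H4OMOM), which adds [2+2] to the strained C4=C6 bond of 11 on the face anti to ring A; cycloreversion opens the three-membered ring, forms C6=C7 and leaves molybdenum on C4, and this alkylidene reacts with 10 so that C4 receives the methylene C3 and the arylmethylidene is regenerated. The closest known reaction types are the enantioselective ring-opening cross-metathesis of 3,3-disubstituted cyclopropenes with terminal alkenes and the molybdenum biphenolate-catalysed ring-opening cross-metathesis of meso norbornenes with styrenes; a cyclopropene with hydrogen on the saturated carbon has not been used. No ring is closed. C5 is not a reacting centre: its configuration follows from which enantiotopic alkene carbon bonds to C7 in the metallacycle, a choice made by the chiral biphenolate (catalyst control), the substrate adding only the anti approach enforced by the doubly ortho-substituted ring A. The E geometry arises because the aryl group on the alkylidene carbon and the C5 bridge lie trans on the metallacyclobutane. The opened alkylidene must be captured by 10 and not by a second molecule of 11, which slow addition of 11 to excess 10 should secure, and the product must stay out of secondary metathesis, which the branching next to its vinyl group should secure. Dilution in 11 lets strain-driven metathesis outrun ene dimerisation.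

Step 9
Reactants: 13 4-(2-hydroxyethyl)phenol
Product: 14 2-[4-(methoxymethoxy)phenyl]ethanol
Conditions: K2CO3, MOMCl, acetone, 0 to 22 °C
Reagents that add atoms: chloromethyl methyl ether, COCCl
Why: K2CO3 deprotonates only the phenol (Williamson etherification), leaving the primary alcohol free.

Step 10
Reactants: 14 2-[4-(methoxymethoxy)phenyl]ethanol
Product: 15 1-(2-bromoethyl)-4-(methoxymethoxy)benzene
Conditions: CBr4, PPh3, CH2Cl2, 0 °C
Reagents that add atoms: tetrabromomethane, BrC(Br)(Br)Br
Why: Appel reaction: the oxyphosphonium salt of the primary alcohol is displaced by bromide under near-neutral conditions that the aryl acetal tolerates.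

Step 11
Reactants: 12 5-methoxy-1,3-bis(methoxymethoxy)-2-{(1E,3R)-1-[4-(methoxymethoxy)phenyl]penta-1,4-dien-3-yl}benzene; 15 1-(2-bromoethyl)-4-(methoxymethoxy)benzene
Product: 17 5-methoxy-1,3-bis(methoxymethoxy)-2-{(1E,3R)-1,7-bis[4-(methoxymethoxy)phenyl]hept-1-en-3-yl}benzene, via alkylborane 16 (not isolated)
Conditions: 9-BBN-H, THF, 0 to 22 °C; then 15, Pd(OAc)2 (4 mol%), PCy3 (8 mol%), K3PO4·H2O, THF, 22 °C
Reagents that add atoms: none
Why: 9-BBN-H adds to the terminal alkene only, boron at C3 (anti-Markovnikov hydroboration; the conjugated internal alkene is far slower), and borane 16 undergoes alkyl–alkyl Suzuki–Miyaura coupling with the primary bromide under the zerovalent palladium–PCy3 conditions established for alkyl bromides with β-hydrogens; the phosphate base is too weak to deprotonate C5.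

Step 12
Reactants: 17 5-methoxy-1,3-bis(methoxymethoxy)-2-{(1E,3R)-1,7-bis[4-(methoxymethoxy)phenyl]hept-1-en-3-yl}benzene
Product: 18 2-iodo-1-methoxy-3,5-bis(methoxymethoxy)-4-{(1E,3R)-1,7-bis[4-(methoxymethoxy)phenyl]hept-1-en-3-yl}benzene
Conditions: NIS (1.0 equiv), MeCN, 0 °C, dark
Reagents that add atoms: N-iodosuccinimide, O=C1CCC(=O)N1I
Why: Electrophilic aromatic iodination of the trioxygenated ring, the most nucleophilic π system in 17; A2 and A6 are interchanged by rotation about A4–C5, so one mono-iodide should result, and the first iodine slows a second substitution.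

Step 13
Reactants: 19 (E)-3-(4-hydroxyphenyl)prop-2-enal
Product: 20 (E)-3-[4-(methoxymethoxy)phenyl]prop-2-enal
Conditions: K2CO3, MOMCl, acetone, 0 to 22 °C
Reagents that add atoms: chloromethyl methyl ether, COCCl
Why: Williamson etherification of the phenol with a base mild enough for the enal.

Step 14
Reactants: 18 2-iodo-1-methoxy-3,5-bis(methoxymethoxy)-4-{(1E,3R)-1,7-bis[4-(methoxymethoxy)phenyl]hept-1-en-3-yl}benzene; 20 (E)-3-[4-(methoxymethoxy)phenyl]prop-2-enal
Product: 22 (E)-1-{6-methoxy-2,4-bis(methoxymethoxy)-3-[(1E,3R)-1,7-bis[4-(methoxymethoxy)phenyl]hept-1-en-3-yl]phenyl}-3-[4-(methoxymethoxy)phenyl]prop-2-en-1-ol (both epimers at the carbinol carbon), via aryllithium 21 (not isolated)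
Conditions: n-BuLi (1.05 equiv), THF, −78 °C, 10 min; then 20, −78 °C; then H2O
Reagents that add atoms: none
Why: Iodine–lithium exchange at −78 °C is faster than proton transfer, so the acidic C5–H is not disturbed; the chelated aryllithium 21 adds 1,2 to the enal (carbonyl addition), and the acid-labile benzylic, allylic carbinol is taken on crude from a neutral work-up.

Step 15
Reactants: 22 (E)-1-{6-methoxy-2,4-bis(methoxymethoxy)-3-[(1E,3R)-1,7-bis[4-(methoxymethoxy)phenyl]hept-1-en-3-yl]phenyl}-3-[4-(methoxymethoxy)phenyl]prop-2-en-1-ol
Product: 23 (E)-1-{6-methoxy-2,4-bis(methoxymethoxy)-3-[(1E,3R)-1,7-bis[4-(methoxymethoxy)phenyl]hept-1-en-3-yl]phenyl}-3-[4-(methoxymethoxy)phenyl]prop-2-en-1-one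
Conditions: MnO2 (excess), CH2Cl2, 22 °C
Reagents that add atoms: none
Why: MnO2 oxidises benzylic and allylic alcohols selectively under neutral conditions; both epimers of 22 converge on the enone and neither the styrene nor C5 is affected.

Step 16
Reactants: 23 (E)-1-{6-methoxy-2,4-bis(methoxymethoxy)-3-[(1E,3R)-1,7-bis[4-(methoxymethoxy)phenyl]hept-1-en-3-yl]phenyl}-3-[4-(methoxymethoxy)phenyl]prop-2-en-1-one
Product: 24 (E)-1-{2,4-dihydroxy-3-[(1E,3R)-1,7-bis(4-hydroxyphenyl)hept-1-en-3-yl]-6-methoxyphenyl}-3-(4-hydroxyphenyl)prop-2-en-1-one
Conditions: 3 M aq HCl, MeOH, 22 °C, under N2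
Reagents that add atoms: none
Why: Acid-catalysed transacetalisation to methanol removes all five MOM groups; dilute HCl in methanol at ambient temperature is the established way to unmask 2'-hydroxy-6'-methoxychalcones of this pattern without flavanone closure, and the reaction is stopped once the last acetal has gone to protect the 4-hydroxystyrene.

## Compound list

1 | 5-methoxyresorcinol | COc1cc(O)cc(O)c1 | starting material
2 | 1-methoxy-3,5-bis(methoxymethoxy)benzene | COc1cc(OCOC)cc(OCOC)c1 | intermediate
3 | [4-methoxy-2,6-bis(methoxymethoxy)phenyl]lithium | COc1cc(OCOC)c([Li])c(OCOC)c1 | intermediate (not isolated)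
4 | 4-methoxy-2,6-bis(methoxymethoxy)benzaldehyde | COc1cc(OCOC)c(C=O)c(OCOC)c1 | intermediate
5 | (E)-{2-[4-methoxy-2,6-bis(methoxymethoxy)phenyl]ethenyl}trimethylsilane | COc1cc(OCOC)c(/C=C/[Si](C)(C)C)c(OCOC)c1 | intermediate
6 | trans-{2,2-dibromo-3-[4-methoxy-2,6-bis(methoxymethoxy)phenyl]cyclopropyl}trimethylsilane (racemic, one enantiomer drawn) | BrC1(Br)[C@H](c2c(OCOC)cc(OC)cc2OCOC)[C@H]1[Si](C)(C)C | intermediate
7 | {2-bromo-3-[4-methoxy-2,6-bis(methoxymethoxy)phenyl]cyclopropyl}trimethylsilane (aryl/silyl trans, both C–Br epimers, racemic) | BrC1[C@H](c2c(OCOC)cc(OC)cc2OCOC)[C@H]1[Si](C)(C)C | intermediate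
8 | 4-acetoxystyrene | CC(=O)Oc1ccc(C=C)cc1 | starting material
9 | potassium 4-ethenylphenolate | [K+].[O-]c1ccc(C=C)cc1 | intermediate (not isolated)
10 | 1-ethenyl-4-(methoxymethoxy)benzene | C=Cc1ccc(OCOC)cc1 | intermediate
11 | 2-(cycloprop-2-en-1-yl)-5-methoxy-1,3-bis(methoxymethoxy)benzene | COc1cc(OCOC)c(C2C=C2)c(OCOC)c1 | intermediate
12 | 5-methoxy-1,3-bis(methoxymethoxy)-2-{(1E,3R)-1-[4-(methoxymethoxy)phenyl]penta-1,4-dien-3-yl}benzene | COc1cc(OCOC)c([C@@H](/C=C/c2ccc(OCOC)cc2)C=C)c(OCOC)c1 | intermediate
13 | 4-(2-hydroxyethyl)phenol | OCCc1ccc(O)cc1 | starting material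
14 | 2-[4-(methoxymethoxy)phenyl]ethanol | COCOc1ccc(CCO)cc1 | intermediate
15 | 1-(2-bromoethyl)-4-(methoxymethoxy)benzene | COCOc1ccc(CCBr)cc1 | intermediate
16 | 9-{(3R,4E)-3-[4-methoxy-2,6-bis(methoxymethoxy)phenyl]-5-[4-(methoxymethoxy)phenyl]pent-4-en-1-yl}-9-borabicyclo[3.3.1]nonane | COc1cc(OCOC)c([C@@H](/C=C/c2ccc(OCOC)cc2)CCB2C3CCCC2CCC3)c(OCOC)c1 | intermediate (not isolated)
17 | 5-methoxy-1,3-bis(methoxymethoxy)-2-{(1E,3R)-1,7-bis[4-(methoxymethoxy)phenyl]hept-1-en-3-yl}benzene | COc1cc(OCOC)c([C@@H](/C=C/c2ccc(OCOC)cc2)CCCCc2ccc(OCOC)cc2)c(OCOC)c1 | intermediate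
18 | 2-iodo-1-methoxy-3,5-bis(methoxymethoxy)-4-{(1E,3R)-1,7-bis[4-(methoxymethoxy)phenyl]hept-1-en-3-yl}benzene | COc1cc(OCOC)c([C@@H](/C=C/c2ccc(OCOC)cc2)CCCCc2ccc(OCOC)cc2)c(OCOC)c1I | intermediate
19 | (E)-3-(4-hydroxyphenyl)prop-2-enal | O=C/C=C/c1ccc(O)cc1 | starting material
20 | (E)-3-[4-(methoxymethoxy)phenyl]prop-2-enal | O=C/C=C/c1ccc(OCOC)cc1 | intermediate
21 | aryllithium of 18 (lithium in place of iodine) | COc1cc(OCOC)c([C@@H](/C=C/c2ccc(OCOC)cc2)CCCCc2ccc(OCOC)cc2)c(OCOC)c1[Li] | intermediate (not isolated)
22 | (E)-1-{6-methoxy-2,4-bis(methoxymethoxy)-3-[(1E,3R)-1,7-bis[4-(methoxymethoxy)phenyl]hept-1-en-3-yl]phenyl}-3-[4-(methoxymethoxy)phenyl]prop-2-en-1-ol (both carbinol epimers) | COc1cc(OCOC)c([C@@H](/C=C/c2ccc(OCOC)cc2)CCCCc2ccc(OCOC)cc2)c(OCOC)c1C(O)/C=C/c1ccc(OCOC)cc1 | intermediate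
23 | (E)-1-{6-methoxy-2,4-bis(methoxymethoxy)-3-[(1E,3R)-1,7-bis[4-(methoxymethoxy)phenyl]hept-1-en-3-yl]phenyl}-3-[4-(methoxymethoxy)phenyl]prop-2-en-1-one | COc1cc(OCOC)c([C@@H](/C=C/c2ccc(OCOC)cc2)CCCCc2ccc(OCOC)cc2)c(OCOC)c1C(=O)/C=C/c1ccc(OCOC)cc1 | intermediate
24 | (E)-1-{2,4-dihydroxy-3-[(1E,3R)-1,7-bis(4-hydroxyphenyl)hept-1-en-3-yl]-6-methoxyphenyl}-3-(4-hydroxyphenyl)prop-2-en-1-one | COc1cc(O)c([C@@H](/C=C/c2ccc(O)cc2)CCCCc2ccc(O)cc2)c(O)c1C(=O)/C=C/c1ccc(O)cc1 | target

## Step count and least certain steps

Total: 16 steps. Longest linear sequence: 12 steps (1, 2, 3, 4, 5, 7, 8, 11, 12, 14, 15, 16). The partners take steps 6, 9, 10 and 13.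

Step 8 (key step, proposed new method). Ene dimerisation or ring-opening oligomerisation of 11 may outrun cross-metathesis. The catalyst may discriminate poorly between the enantiotopic carbons. An ortho acetal oxygen may chelate the C4 alkylidene and stall turnover. Secondary metathesis at the vinyl group would level the two arms. The fallback uses known chemistry and sets out from 4 and 10:
- Vinylmagnesium bromide adds to 4 to give racemic 1-[4-methoxy-2,6-bis(methoxymethoxy)phenyl]prop-2-en-1-ol F1.
- Cross-metathesis of 10 with vinylboronic acid pinacol ester (second-generation Grubbs catalyst) gives (E)-2-{2-[4-(methoxymethoxy)phenyl]ethenyl}-4,4,5,5-tetramethyl-1,3,2-dioxaborolane F2, and KHF2 converts it into potassium (E)-trifluoro{2-[4-(methoxymethoxy)phenyl]ethenyl}borate F3.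
- Enantioselective allylic vinylation of F1 with F3, catalysed by [Ir(cod)Cl]2 and a chiral phosphoramidite–alkene ligand under the acidic conditions of that method, forms the branched 1,4-diene and comes back to the route at 12.

Step 4. Addition of dibromocarbene to the hindered, twisted alkenylsilane may be slow, so that carbene hydrolysis or insertion into the acetal C–H bonds takes over. The fallback sets out from 4:
- Wittig methylenation gives 2-ethenyl-5-methoxy-1,3-bis(methoxymethoxy)benzene F4.
- Dibromocyclopropanation of this unhindered styrene gives 2-(2,2-dibromocyclopropyl)-5-methoxy-1,3-bis(methoxymethoxy)benzene F5.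
- Reduction with EtMgBr and Ti(OiPr)4 gives 2-(2-bromocyclopropyl)-5-methoxy-1,3-bis(methoxymethoxy)benzene F6.
- KOtBu in DMSO removes HBr and comes back at 11.

This gives up the regiochemical security of the silicon route, since the benzylic hydrogen can now be lost.

Step 11. Bromide 15 may lose HBr to give 10, by base or by β-hydride elimination at palladium, before it couples; hydroboration next to ring A may be slow. The fallback sets out from 12:
- Hydroboration as before and oxidation of 16 with NaOH/H2O2 give (3R,4E)-3-[4-methoxy-2,6-bis(methoxymethoxy)phenyl]-5-[4-(methoxymethoxy)phenyl]pent-4-en-1-ol F7.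
- I2, PPh3 and imidazole give 2-{(1E,3R)-5-iodo-1-[4-(methoxymethoxy)phenyl]pent-1-en-3-yl}-5-methoxy-1,3-bis(methoxymethoxy)benzene F8.
- Bromide 15 and magnesium give {2-[4-(methoxymethoxy)phenyl]ethyl}magnesium bromide F9, which is coupled with F8 under Li2CuCl4 catalysis in THF at −20 °C and comes back at 17.

The phenethyl unit is now the nucleophile and cannot eliminate.

Step 14. On warming, aryllithium 21 may take the C5 proton, with racemisation or alkene migration, or may add sluggishly because of its two ortho substituents. The fallback sets out from 18 and uses no carbanion: carbonylative Suzuki–Miyaura coupling of 18 with CO and the boronate F2 of the first fallback (Pd(PPh3)2Cl2, K2CO3, anisole, 80 °C) gives the enone directly and comes back at 23.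

Step 16. The A5 phenol may close onto the enone (flavanone), or the A3 phenol onto the protonated styrene, before the slowest acetal is cleaved. The fallback sets out from 18 and moves the acid step ahead of the enone:
- Stille coupling with tributyl(1-ethoxyvinyl)stannane (Pd(PPh3)4, toluene, 100 °C) gives 2-(1-ethoxyethenyl)-1-methoxy-3,5-bis(methoxymethoxy)-4-{(1E,3R)-1,7-bis[4-(methoxymethoxy)phenyl]hept-1-en-3-yl}benzene F10.
- Dilute HCl in methanol hydrolyses the enol ether and the four acetals to 1-{2,4-dihydroxy-3-[(1E,3R)-1,7-bis(4-hydroxyphenyl)hept-1-en-3-yl]-6-methoxyphenyl}ethanone F11.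
- Claisen–Schmidt condensation of F11 with 4-hydroxybenzaldehyde (KOH, EtOH/H2O, 22 °C) comes back at 24 under basic conditions.

## Further compounds

F1 | step 8 | 1-[4-methoxy-2,6-bis(methoxymethoxy)phenyl]prop-2-en-1-ol (racemic) | COc1cc(OCOC)c(C(O)C=C)c(OCOC)c1
F2 | step 8 | (E)-2-{2-[4-(methoxymethoxy)phenyl]ethenyl}-4,4,5,5-tetramethyl-1,3,2-dioxaborolane | COCOc1ccc(/C=C/B2OC(C)(C)C(C)(C)O2)cc1
F3 | step 8 | potassium (E)-trifluoro{2-[4-(methoxymethoxy)phenyl]ethenyl}borate | [K+].COCOc1ccc(/C=C/[B-](F)(F)F)cc1
F4 | step 4 | 2-ethenyl-5-methoxy-1,3-bis(methoxymethoxy)benzene | COc1cc(OCOC)c(C=C)c(OCOC)c1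
F5 | step 4 | 2-(2,2-dibromocyclopropyl)-5-methoxy-1,3-bis(methoxymethoxy)benzene (racemic) | COc1cc(OCOC)c(C2CC2(Br)Br)c(OCOC)c1
F6 | step 4 | 2-(2-bromocyclopropyl)-5-methoxy-1,3-bis(methoxymethoxy)benzene (cis and trans, racemic) | COc1cc(OCOC)c(C2CC2Br)c(OCOC)c1
F7 | step 11 | (3R,4E)-3-[4-methoxy-2,6-bis(methoxymethoxy)phenyl]-5-[4-(methoxymethoxy)phenyl]pent-4-en-1-ol | COc1cc(OCOC)c([C@@H](/C=C/c2ccc(OCOC)cc2)CCO)c(OCOC)c1
F8 | step 11 | 2-{(1E,3R)-5-iodo-1-[4-(methoxymethoxy)phenyl]pent-1-en-3-yl}-5-methoxy-1,3-bis(methoxymethoxy)benzene | COc1cc(OCOC)c([C@@H](/C=C/c2ccc(OCOC)cc2)CCI)c(OCOC)c1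
F9 | step 11 | {2-[4-(methoxymethoxy)phenyl]ethyl}magnesium bromide | COCOc1ccc(CC[Mg]Br)cc1
F0 | step 14 | none | none
F10 | step 16 | 2-(1-ethoxyethenyl)-1-methoxy-3,5-bis(methoxymethoxy)-4-{(1E,3R)-1,7-bis[4-(methoxymethoxy)phenyl]hept-1-en-3-yl}benzene | COc1cc(OCOC)c([C@@H](/C=C/c2ccc(OCOC)cc2)CCCCc2ccc(OCOC)cc2)c(OCOC)c1C(=C)OCC
F11 | step 16 | 1-{2,4-dihydroxy-3-[(1E,3R)-1,7-bis(4-hydroxyphenyl)hept-1-en-3-yl]-6-methoxyphenyl}ethanone | COc1cc(O)c([C@@H](/C=C/c2ccc(O)cc2)CCCCc2ccc(O)cc2)c(O)c1C(C)=O
A1 | alternative 1 | pentakis(tert-butyldimethylsilyl) ether of the target | COc1cc(O[Si](C)(C)C(C)(C)C)c([C@@H](/C=C/c2ccc(O[Si](C)(C)C(C)(C)C)cc2)CCCCc2ccc(O[Si](C)(C)C(C)(C)C)cc2)c(O[Si](C)(C)C(C)(C)C)c1C(=O)/C=C/c1ccc(O[Si](C)(C)C(C)(C)C)cc1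
A2 | alternative 1 | (R)-1-{2,4-bis(tert-butyldimethylsilyloxy)-3-[7-(4-tert-butyldimethylsilyloxyphenyl)hept-1-en-3-yl]-6-methoxyphenyl}prop-2-en-1-one | COc1cc(O[Si](C)(C)C(C)(C)C)c([C@@H](C=C)CCCCc2ccc(O[Si](C)(C)C(C)(C)C)cc2)c(O[Si](C)(C)C(C)(C)C)c1C(=O)C=C
A3 | alternative 1 | [4-(tert-butyldimethylsilyloxy)phenyl]boronic acid | CC(C)(C)[Si](C)(C)Oc1ccc(B(O)O)cc1
A4 | alternative 2 | 7-methoxy-5-(methoxymethoxy)-2-[4-(methoxymethoxy)phenyl]-2H-chromene (racemic) | COc1cc(OCOC)c2C=CC(c3ccc(OCOC)cc3)Oc2c1
A5 | alternative 2 | 5-methoxy-3-(methoxymethoxy)-2-(trimethylsilyl)phenyl trifluoromethanesulfonate | COc1cc(OS(=O)(=O)C(F)(F)F)c([Si](C)(C)C)c(OCOC)c1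
A6 | alternative 3 | tetrakis(tert-butyldimethylsilyl) ether of 2-[(1E,3R)-1,7-bis(4-hydroxyphenyl)hept-1-en-3-yl]-5-methoxybenzene-1,3-diol | COc1cc(O[Si](C)(C)C(C)(C)C)c([C@@H](/C=C/c2ccc(O[Si](C)(C)C(C)(C)C)cc2)CCCCc2ccc(O[Si](C)(C)C(C)(C)C)cc2)c(O[Si](C)(C)C(C)(C)C)c1
A7 | alternative 3 | 2-ethenyl-5-methoxy-1,3-bis(tert-butyldimethylsilyloxy)benzene | COc1cc(O[Si](C)(C)C(C)(C)C)c(C=C)c(O[Si](C)(C)C(C)(C)C)c1
A8 | alternative 3 | tert-butyl[4-(3-iodopropyl)phenoxy]dimethylsilane | CC(C)(C)[Si](C)(C)Oc1ccc(CCCI)cc1
A9 | alternative 3 | (E)-[4-(2-bromoethenyl)phenoxy](tert-butyl)dimethylsilane | CC(C)(C)[Si](C)(C)Oc1ccc(/C=C/Br)cc1
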